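If protic impurity takes partner one for one, a flask has the charge of partner minus the impurity to spend on everything else. This is the spendable partner, 0.0550 M in each of the three new flasks. Each starting material consumed costs one partner and each over-reaction a second, while each target still standing has been paid for once, so at the end of the spending:

consumed starting material = (spendable partner + target) / 2

| flask | starting material | partner | protic impurity | temperature | remark | time |
|---|---|---|---|---|---|---|
| spring | 0.025 M | 0.060 M | 5 mM | 55 °C | run made earlier |  |
| autumn | 0.038 M | 0.060 M | 5 mM | 85 °C | run made earlier |  |
| winter | 0.050 M | 0.060 M | 10 mM | 55 °C | run made earlier |  |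
| Tuesday's | 0.050 M | 0.0600 M | 5.00 mM | 110 °C |  | 3.0 min |
| Thursday's | 0.050 M | 0.0600 M | 5.00 mM | 60 °C |  | 3.0 min |
| Saturday's | 0.050 M | 0.0600 M | 5.00 mM | 85 °C |  | 3.0 min |

- spring (time / min: target / %, starting material / %): 2.50: 6.1, 28.6; 5.00: 0.7, 20.8; 12.0: 0.1, 15.9; 30.0: 0, 9.4
- autumn (time / min: target / %, starting material / %): 0.500: 3.2, 51.2; 1.00: 1.4, 43.5; 3.00: 0.8, 34.2; 6.00: 1.1, 28.7
- winter (time / min: target / %, starting material / %): 2.50: 35.8, 33.1; 5.00: 35.6, 31.9; 12.0: 35.4, 33.1; 30.0: 34.8, 33.0

(each reading ± 0.5 percentage points)

- candidate steps: partner + protic impurity -> quenched reagent; partner + target -> over-reaction product; starting material + partner + target -> 2 target; starting material + partner -> target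

1. the flask that comes out highest in amount of target, in percent of the starting material charged, or "all alike" when all lie within 1.5 percentage points (Tuesday's / Thursday's / Saturday's / all alike)
2. target at the end, in percent of the starting material charged, Tuesday's
3. target at the end, in percent of the starting material charged, Thursday's
4. target at the end, in percent of the starting material charged, Saturday's

The winter run tests this rule. Its charges allow 0.0500 M, and its last readings show 0.0496 M spent, while its starting material stands flat from 33.1% to 33.0%.

For Saturday's flask the curve of target can be drawn against starting material consumed. The second quantity needed is the selectivity factor, the over-reaction constant over that of the target-made step, which is a concentration. Reckoned with those two steps: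

target gained per starting material consumed = 1 − selectivity factor / starting material present

The first autumn reading, at the same temperature, gives as a reading, with its scatter, a factor of 0.0259 M. The slope therefore starts at 0.482. It crosses zero at a crest, when starting material has fallen to 51.8% of its charge, and target there is 0.00707 M, or 14.1%. The crest has cost 0.0412 M, leaving 0.0138 M of spendable partner, which consumes about 0.00692 M more starting material. Over that stretch the curve is replaced by its mean slope, −0.182, and the level comes out at 11.6%.

The forecast names Thursday's, with 1%, 33.5% and 13% for Tuesday's, Thursday's and Saturday's, the last above this reckoning, and says of Tuesday's flask that "target collapses to a trace".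

The flasks give 0.732%, 29.9% and 5.87%, so Thursday's is highest, and Saturday's lies 5.7 percentage points under the reckoning. In Saturday's flask, at 0.169 min, target was being made 1.02 times as fast as it was used up. Spendable partner and Saturday's target together return a conversion of 57.9%, and the flask shows 57.9%.

    partner + protic impurity → quenched reagent (k = 15.0 M⁻¹ s⁻¹, Ea = 61.0 kJ mol⁻¹)
    partner + target → over-reaction product (k = 2.10 M⁻¹ s⁻¹, Ea = 68.0 kJ mol⁻¹)
    starting material + partner + target → 2 target (k = 120 M⁻² s⁻¹, Ea = 41.0 kJ mol⁻¹)
    starting material + partner → target (k = 0.0430 M⁻¹ s⁻¹, Ea = 53.0 kJ mol⁻¹)
    (constants at 60 °C)

A neighbour of Saturday's flask, charged with 0.036 M of partner, has 0.0310 M to spend, so the rule with no target standing puts its remaining starting material at 69.0%. Its computed target of 9.92%, with partner at 0%, moves that by the rule to 64.0%, and the flask holds 64.0%.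

Readings and results were computed on assumed constants; scatter was added.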